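**Retrosynthetic overview**

1. Labels: decalin C1–C10 with linker C11H2 (drimane numbering); ring C1′(CH3)=C2′H–C3′H(OH)–C4′(C11)(–O–)–C5′H(–O–)–C6′H(OH); Dr = decalin residue of 7 bonded through C9 (4α-CO2CH2CH2SiMe3, 4β-CH3, 5α-H, 8-CH3, C7=C8, 9α-H, 10β-CH3).
2. 18 ⇐ silyl ester 17 ⇐ ring-closing metathesis (C1′=C2′) of acyclic epoxy diol 16, which already carries the oxirane and all four stereocentres of that ring.
3. Enabling feature: the cis-oxirane C4′–C5′ places C3′ and C6′ on one side, and the only ring olefin C1′=C2′ lies between these two carbinols, so the ring is a 1,7-diene retron. Both OH groups anti to the oxirane O is the threo,threo array of a doubly hydroxyl-directed epoxidation of (Z)-ene-1,4-diol 15; ketone reduction on a preformed ring would give the syn array instead.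
4. 15 ⇐ alkyne 7 by asymmetric alkynylation of methacrolein (C6′), trans-hydrosilylation/iodination and carbonylative vinylation (C4′–C3′), then CBS reduction (C3′).
5. 7 ⇐ levopimaric acid 1 (rings A/B with C4, C5, C9, C10 from the pool) by ozonolysis of ring C, alkyne homologation and enol triflate methylation; ring order: A/B (pool) → oxirane (step 12) → carbocycle C1′–C6′ (step 13).

Key step: step 13

Assumption: levopimaric acid is used as purchased (air- and acid-sensitive resin acid), and the ProPhenol and CBS enantiomers named are those expected from the usual models to give C6′ (S) in 9 and C3′ (R) in 15; the antipodal catalyst would be taken if the opposite sense were found.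

**Route**

Step 1
Reactants: 1 levopimaric acid
Product: 2 2-(trimethylsilyl)ethyl levopimarate
Conditions: Me3SiCH2CH2OH, PPh3, DIAD, THF, 0 °C → rt
Reagents that add atoms: 2-(trimethylsilyl)ethanol, C[Si](C)(C)CCO
Why: Mitsunobu esterification, in which the hindered tertiary carboxylate only has to attack the activated primary alkoxyphosphonium ion, so the ester should form under neutral conditions that do not isomerise the homoannular diene; no stereocentre is touched.

Step 2
Reactants: 2 2-(trimethylsilyl)ethyl levopimarate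
Product: 3 keto aldehyde (trans-decalin silyl ester with C8 ketone and C9β–C11H2–CHO; 4β-CH3, 5α-H, 9α-H, 10β-CH3)
Conditions: O3, pyridine, CH2Cl2, −78 °C
Reagents that add atoms: ozone, [O-][O+]=O
Why: Ozonolysis in the presence of pyridine should cleave both ring-C olefins (C8=C14 and C12=C13) directly to carbonyl groups, leaving the C8 ketone and the side-chain aldehyde on the intact decalin; C9 is α to the new ketone, but its equatorial side chain (9α-H) is the stable epimer.

Step 3
Reactants: 3 keto aldehyde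
Product: 4 alkynyl ketone (as 3, with C9β–C11H2–C4′≡C5′H)
Conditions: dimethyl (1-diazo-2-oxopropyl)phosphonate, K2CO3, MeOH, 0 °C → rt
Reagents that add atoms: dimethyl (1-diazo-2-oxopropyl)phosphonate, CC(=O)C(=[N+]=[N-])P(=O)(OC)OC
Why: Seyferth–Gilbert homologation (Ohira–Bestmann protocol) converts the aldehyde into the terminal alkyne while the hindered C8 ketone and the neopentyl-type ester should not react; the aldehyde carbon becomes C4′ and the added carbon C5′.

Step 4
Reactants: 4 alkynyl ketone
Product: 6 C7=C8 enol triflate of ketone 4 (8-triflyloxy), via potassium enolate 5 (not isolated)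
Conditions: KHMDS (1.05 equiv), THF, −78 °C; then PhNTf2, −78 → 0 °C
Reagents that add atoms: N-phenylbis(trifluoromethanesulfonimide), O=S(=O)(N(c1ccccc1)S(=O)(=O)C(F)(F)F)C(F)(F)F
Why: Kinetic enolisation and O-triflation: the bulky amide should remove the unhindered C7–H rather than the tertiary C9–H, and the ketone is more acidic than the alkyne C–H, so the C7=C8 enol triflate forms and C9 is not epimerised.

Step 5
Reactants: 6 enol triflate
Product: 7 alkyne Dr–C11H2–C4′≡C5′H (8-methyl, C7=C8)
Conditions: Me2CuLi (from MeLi and CuI, 3 equiv), THF, −20 → 0 °C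
Reagents that add atoms: lithium dimethylcuprate, [Li+].C[Cu-]C
Why: Cuprate coupling of an enol triflate (McMurry–Scott reaction) replaces OTf by CH3 with the olefin fixed at C7=C8; the alkyne C–H is at most reversibly metalated and the hindered ester is inert to the cuprate.

Step 6
Reactants: 7 alkyne Dr–C11H2–C≡CH, 8 methacrolein
Product: 9 (6′S)-propargylic alcohol Dr–C11H2–C4′≡C5′–C6′H(OH)–C1′(CH3)=CH2
Conditions: Me2Zn, (R,R)-ProPhenol (20 mol %), Ph3P=O (40 mol %), toluene, 4 °C
Reagents that add atoms: none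
Why: Zinc–ProPhenol-catalysed alkynylation of an enal (Trost): the dinuclear zinc catalyst should deliver the alkynylzinc to the Re face of methacrolein, setting C6′ as (S) under catalyst control, since the remote decalin centres exert no influence.

Step 7
Reactants: 9 propargylic alcohol
Product: 10 (Z)-vinylsilane Dr–C11H2–C4′(SiEt3)=C5′H–C6′H(OH)–C1′(CH3)=CH2 (Si cis to C6′, 6′R)
Conditions: Et3SiH, [Cp*Ru(MeCN)3]PF6 (5 mol %), CH2Cl2, 0 °C → rt
Reagents that add atoms: triethylsilane, CC[SiH](CC)CC
Why: Ruthenium-catalysed trans-hydrosilylation of a propargylic alcohol (Trost): H and Si add anti and the hydroxyl group steers silicon to the distal alkyne carbon C4′, so Si ends cis to C6′, as needed for the later cis relation of C3′ and C6′; the olefins are not hydrosilylated.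

Step 8
Reactants: 10 (Z)-vinylsilane
Product: 11 (Z)-vinyl iodide Dr–C11H2–C4′(I)=C5′H–C6′H(OH)–C1′(CH3)=CH2 (I cis to C6′)
Conditions: NIS, 2,6-lutidine (cat.), MeCN/ClCH2CN, 0 °C
Reagents that add atoms: N-iodosuccinimide, O=C1CCC(=O)N1I
Why: Iododesilylation: ipso attack of I+ on the vinylsilane, favoured by the β-silicon effect, should replace SiEt3 by iodine with retention of olefin geometry and faster than iodine adds to the other olefins.

Step 9
Reactants: 11 (Z)-vinyl iodide
Product: 12 triethylsilyl ether of 11 (C6′–OSiEt3)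
Conditions: TESCl, imidazole, CH2Cl2, 0 °C
Reagents that add atoms: chlorotriethylsilane, CC[Si](Cl)(CC)CC
Why: Silylation of the secondary alcohol prevents lactol formation with the C3′ ketone made in the next step; no stereocentre is affected.

Step 10
Reactants: 12 silyl ether
Product: 13 (Z)-dienone CH2=C2′H–C3′(=O)–C4′(C11H2Dr)=C5′H–C6′H(OSiEt3)–C1′(CH3)=CH2 (C3′ cis to C6′)
Conditions: CO (1 atm), CH2=CHSnBu3, Pd2(dba)3 (5 mol %), AsPh3 (20 mol %), THF, 45 °C
Reagents that add atoms: carbon monoxide, [C-]#[O+]; tributyl(vinyl)stannane, C=C[Sn](CCCC)(CCCC)CCCC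
Why: Carbonylative Stille coupling: oxidative addition, CO insertion and vinyl transfer should give the divinyl ketone with retention of the (Z)-olefin, so C3′ is installed cis to C6′.

Step 11
Reactants: 13 (Z)-dienone
Product: 15 (3′R,6′R)-(Z)-ene-1,4-diol CH2=C2′H–C3′H(OH)–C4′(C11H2Dr)=C5′H–C6′H(OH)–C1′(CH3)=CH2, via TES-protected carbinol 14 (not isolated)
Conditions: (S)-Me-CBS (0.5 equiv), catecholborane, toluene, −78 °C; then MeOH, PPTS, rt
Reagents that add atoms: none
Why: Corey–Bakshi–Shibata reduction: the oxazaborolidine should bind the ketone anti to the bulky α-branched alkenyl group (vinyl as the small group) and deliver hydride in the 1,2-sense to give C3′ (R), after which acidic methanolysis removes the TES group.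

Step 12
Reactants: 15 (Z)-ene-1,4-diol
Product: 16 (3′R,4′S,5′R,6′S)-epoxy diol (cis-oxirane C4′–C5′, vinyl on C3′, isopropenyl on C6′)
Conditions: Ti(OiPr)4 (1.1 equiv), t-BuOOH, 4 Å MS, CH2Cl2, −20 °C
Reagents that add atoms: tert-butyl hydroperoxide, CC(C)(C)OO
Why: Titanium-alkoxide-directed epoxidation of an allylic alcohol: only olefins allylic to a titanium-bound hydroxyl react, so C7=C8 is spared, and the trisubstituted C4′=C5′ bond flanked by both carbinols is the most nucleophilic of them; with each carbinol H eclipsing the (Z)-olefin (A1,3 strain) both hydroxyls lie on the same face and deliver oxygen there, which should give the threo,threo epoxy diol with C4′ (S) and C5′ (R).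

Step 13
Reactants: 16 epoxy diol
Product: 17 2-(trimethylsilyl)ethyl ester of the target (carbocycle C1′–C6′ closed)
Conditions: Grubbs II (10 mol %), 1,4-benzoquinone (20 mol %), toluene (2 mM), 60 °C
Reagents that add atoms: none
Why: Ring-closing metathesis by the Chauvin mechanism: the ruthenium alkylidene loads on the monosubstituted vinyl group at C2′, forms a ruthenacyclobutane with the isopropenyl olefin at C1′ and collapses with loss of ethene to the C1′=C2′ bond. The closest known reaction type is RCM of oxygenated octa-1,7-dienes to conduritol- and epoxyquinol-type cyclohexenes, including trisubstituted olefins from isopropenyl carbinols. The carbocycle closes as a six-membered ring by [2+2]/retro-[2+2], and its olefin is necessarily (Z) and trisubstituted. No stereocentre is created: C3′, C4′, C5′ and C6′ are carried in from 16 and none is epimerisable under the neutral conditions. The step needs chemoselectivity for the two terminal olefins over the trisubstituted C7=C8 bond, and cyclisation must beat dimerisation and Ru–H isomerisation of the allylic alcohols; the cis-oxirane, which holds both alkenyl carbinols on one side, high dilution and benzoquinone should secure this.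

Step 14
Reactants: 17 silyl ester of the target
Product: 18 target acid
Conditions: TBAF, THF, 0 °C → rt; pH 5 buffer work-up
Reagents that add atoms: none
Why: Fluoride-induced fragmentation of the 2-(trimethylsilyl)ethyl ester (attack at silicon, loss of ethene) should free the hindered acid without attack at the carbonyl and without acid, so the oxirane, the allylic alcohols and all stereocentres are preserved.

**Compound list**

1 | levopimaric acid (abieta-8(14),12-dien-18-oic acid; 4α-CO2H, 4β-CH3, 5α-H, 9α-H, 10β-CH3) | CC(C)C1=CC[C@H]2C(=C1)CC[C@@H]3[C@]2(C)CCC[C@@]3(C)C(=O)O | starting material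
2 | 2-(trimethylsilyl)ethyl levopimarate | CC(C)C1=CC[C@H]2C(=C1)CC[C@@H]3[C@]2(C)CCC[C@@]3(C)C(=O)OCC[Si](C)(C)C | intermediate
3 | keto aldehyde: C8 ketone, C9β–CH2CHO, 4α-silyl ester | O=CC[C@H]1C(=O)CC[C@@H]2[C@]1(C)CCC[C@@]2(C)C(=O)OCC[Si](C)(C)C | intermediate
4 | alkynyl ketone: C8 ketone, C9β–CH2C≡CH | C#CC[C@H]1C(=O)CC[C@@H]2[C@]1(C)CCC[C@@]2(C)C(=O)OCC[Si](C)(C)C | intermediate
5 | potassium C7=C8 enolate of 4 | C#CC[C@H]1C([O-])=CC[C@@H]2[C@]1(C)CCC[C@@]2(C)C(=O)OCC[Si](C)(C)C.[K+] | intermediate
6 | C7=C8 enol triflate of 4 | C#CC[C@H]1C(OS(=O)(=O)C(F)(F)F)=CC[C@@H]2[C@]1(C)CCC[C@@]2(C)C(=O)OCC[Si](C)(C)C | intermediate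
7 | alkyne Dr–C11H2–C≡CH (8-methyl, C7=C8) | C#CC[C@H]1C(C)=CC[C@@H]2[C@]1(C)CCC[C@@]2(C)C(=O)OCC[Si](C)(C)C | intermediate
8 | methacrolein (2-methylprop-2-enal) | C=C(C)C=O | starting material
9 | (6′S)-propargylic alcohol | C=C(C)[C@H](O)C#CC[C@H]1C(C)=CC[C@@H]2[C@]1(C)CCC[C@@]2(C)C(=O)OCC[Si](C)(C)C | intermediate
10 | (Z)-vinylsilane (SiEt3 on C4′, cis to C6′; 6′R) | CC[Si](CC)(CC)/C(C[C@H]1C(C)=CC[C@@H]2[C@]1(C)CCC[C@@]2(C)C(=O)OCC[Si](C)(C)C)=C\[C@@H](O)C(C)=C | intermediate
11 | (Z)-vinyl iodide (I on C4′, cis to C6′; 6′R) | I/C(C[C@H]1C(C)=CC[C@@H]2[C@]1(C)CCC[C@@]2(C)C(=O)OCC[Si](C)(C)C)=C\[C@@H](O)C(C)=C | intermediate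
12 | triethylsilyl ether of 11 | I/C(C[C@H]1C(C)=CC[C@@H]2[C@]1(C)CCC[C@@]2(C)C(=O)OCC[Si](C)(C)C)=C\[C@@H](O[Si](CC)(CC)CC)C(C)=C | intermediate
13 | (Z)-dienone (C3′ ketone cis to C6′–OTES) | C=CC(=O)/C(C[C@H]1C(C)=CC[C@@H]2[C@]1(C)CCC[C@@]2(C)C(=O)OCC[Si](C)(C)C)=C\[C@@H](O[Si](CC)(CC)CC)C(C)=C | intermediate
14 | (3′R)-carbinol with C6′–OTES | C=C[C@@H](O)/C(C[C@H]1C(C)=CC[C@@H]2[C@]1(C)CCC[C@@]2(C)C(=O)OCC[Si](C)(C)C)=C\[C@@H](O[Si](CC)(CC)CC)C(C)=C | intermediate
15 | (3′R,6′R)-(Z)-ene-1,4-diol | C=C[C@@H](O)/C(C[C@H]1C(C)=CC[C@@H]2[C@]1(C)CCC[C@@]2(C)C(=O)OCC[Si](C)(C)C)=C\[C@@H](O)C(C)=C | intermediate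
16 | (3′R,4′S,5′R,6′S)-epoxy diol | C=C[C@@H](O)[C@]1(C[C@H]2C(C)=CC[C@@H]3[C@]2(C)CCC[C@@]3(C)C(=O)OCC[Si](C)(C)C)O[C@@H]1[C@@H](O)C(C)=C | intermediate
17 | 2-(trimethylsilyl)ethyl ester of the target | CC1=C[C@@H](O)[C@]2(C[C@H]3C(C)=CC[C@@H]4[C@]3(C)CCC[C@@]4(C)C(=O)OCC[Si](C)(C)C)O[C@@H]2[C@H]1O | intermediate
18 | target acid (3′R,4′S,5′R,6′S; 4α-CO2H) | CC1=C[C@@H](O)[C@]2(C[C@H]3C(C)=CC[C@@H]4[C@]3(C)CCC[C@@]4(C)C(=O)O)O[C@@H]2[C@H]1O | target

Total step count: 14. Longest linear sequence: 14 steps (1 → 18).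

**Steps most likely to fail**

Step 13 (ring-closing metathesis). The risk is Ru–H-mediated isomerisation of the free allylic alcohols to ketones, binding of ruthenium by the 1,4-diol/oxirane array, or slow uptake of the isopropenyl olefin with dimerisation at the vinyl group. The fallback closes the ring on a fully masked substrate and merges all deprotections. It sets out from 16, which is silylated (TESOTf, 2,6-lutidine) to the bis(triethylsilyl) ether of 16 F1. RCM of this ether (Hoveyda–Grubbs II, toluene, 80 °C) should give the bis(triethylsilyl) ether of 17 F2. Excess TBAF then removes both silyl ethers and the silylethyl ester together, and the route is rejoined at 18.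

Step 11 (CBS reduction). The risk is poor facial discrimination between the vinyl and the substituted alkenyl group, or competing 1,4-reduction of the vinyl ketone. The fallback makes the small group a linear alkyne and sets C3′ by transfer hydrogenation. It sets out from 12, which under carbonylative Sonogashira conditions (trimethylsilylacetylene, CO, PdCl2(PPh3)2, CuI, Et3N) should give the silyl ynone F3. Noyori transfer hydrogenation (Ru–TsDPEN, i-PrOH, catalyst antipode chosen for the required sense) should give the propargylic alcohol F4, and K2CO3/MeOH the terminal alkyne F5. Lindlar semi-hydrogenation of the alkyne then rejoins the route at 14, which is desilylated as in step 11.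

Step 7 (trans-hydrosilylation). The risk is loss of regiocontrol (silicon delivered to C5′) or ruthenium-catalysed redox isomerisation of the propargylic alcohol. The fallback fixes the regiochemistry with a silicon tether. It sets out from 9, which with 1,1,3,3-tetramethyldisilazane should give the dimethylsilyl ether F6. Intramolecular endo-dig trans-hydrosilylation ([Cp*Ru(MeCN)3]PF6) can then only place silicon on C4′ and should give the 2,5-dihydro-1,2-oxasilole F7. Ring-opening iododesilylation with NIS rejoins the route at 11.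

**Further compounds**

F1 | step 13 | bis(triethylsilyl) ether of 16 | C=C[C@@H](O[Si](CC)(CC)CC)[C@]1(C[C@H]2C(C)=CC[C@@H]3[C@]2(C)CCC[C@@]3(C)C(=O)OCC[Si](C)(C)C)O[C@@H]1[C@@H](O[Si](CC)(CC)CC)C(C)=C
F2 | step 13 | bis(triethylsilyl) ether of 17 | CC1=C[C@@H](O[Si](CC)(CC)CC)[C@]2(C[C@H]3C(C)=CC[C@@H]4[C@]3(C)CCC[C@@]4(C)C(=O)OCC[Si](C)(C)C)O[C@@H]2[C@H]1O[Si](CC)(CC)CC
F3 | step 11 | (Z)-alkenyl trimethylsilylethynyl ketone (C3′ ketone, C6′–OTES) | C[Si](C)(C)C#CC(=O)/C(C[C@H]1C(C)=CC[C@@H]2[C@]1(C)CCC[C@@]2(C)C(=O)OCC[Si](C)(C)C)=C\[C@@H](O[Si](CC)(CC)CC)C(C)=C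
F4 | step 11 | C3′ propargylic alcohol with silylated alkyne | C[Si](C)(C)C#C[C@@H](O)/C(C[C@H]1C(C)=CC[C@@H]2[C@]1(C)CCC[C@@]2(C)C(=O)OCC[Si](C)(C)C)=C\[C@@H](O[Si](CC)(CC)CC)C(C)=C
F5 | step 11 | C3′ propargylic alcohol with terminal alkyne | C#C[C@@H](O)/C(C[C@H]1C(C)=CC[C@@H]2[C@]1(C)CCC[C@@]2(C)C(=O)OCC[Si](C)(C)C)=C\[C@@H](O[Si](CC)(CC)CC)C(C)=C
F6 | step 7 | dimethylsilyl ether of 9 | C=C(C)[C@H](O[SiH](C)C)C#CC[C@H]1C(C)=CC[C@@H]2[C@]1(C)CCC[C@@]2(C)C(=O)OCC[Si](C)(C)C
F7 | step 7 | 2,2-dimethyl-2,5-dihydro-1,2-oxasilole (Si on C4′, ring O on C6′) | C=C(C)[C@@H]1O[Si](C)(C)C(C[C@H]2C(C)=CC[C@@H]3[C@]2(C)CCC[C@@]3(C)C(=O)OCC[Si](C)(C)C)=C1
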